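**Retrosynthetic overview**
- The bridge C–C bond is cut last: the target comes from a ring B ortho-quinone methide (released from a benzylic sulfone) and the ring A chroman ketone as C6 nucleophile, joined enantioselectively.
- The sulfone comes from the ring B chroman ketone, 6-methylheptanal and a sulfinic acid.
- Both chroman ketones come from one common 5,7-bis(silyloxy)-2,2-dimethylchroman by C8 Friedel–Crafts acylation with (R)-2-methylbutanoic acid or isobutyric acid.
- The common chroman comes from isoprene annulation onto the single free OH of 3,5-bis(silyloxy)phenol. That phenol comes from resorcinol bis-silyl ether by C–H borylation and a boron-to-oxygen 1,2-aryl shift, which creates the phloroglucinol pattern and the one oxygen (the later ring oxygen) that steers all later regiochemistry.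
- Ring order: the benzene ring is bought (resorcinol); the pyran ring is made once on the common chroman and serves both halves; the two halves are joined in the last step.

Assumptions: acid 7 is bought as the single R enantiomer; the target is R at the acyl α-carbon and R at the bridge carbon (ring A aryl ranks above ring B aryl); the facial sense of step 8 must be confirmed (ECD or crystallography), and the catalyst pseudoenantiomer that furnishes 20 is the one used.

**Route**

Step 1
Reactants: 1 resorcinol (benzene-1,3-diol)
Product: 2 1,3-bis(tert-butyldimethylsilyloxy)benzene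
Conditions: t-BuMe2SiCl (2.3 equiv), imidazole (4 equiv), DMF, 0 °C → rt
Reagents that add atoms: tert-butyldimethylsilyl chloride, CC(C)(C)[Si](C)(C)Cl
Why: Imidazole-promoted O-silylation of both phenols is routine, and the two bulky silyl ethers later shield the ring carbons next to them (protection; no stereocentre).

Step 2
Reactants: 2 1,3-bis(tert-butyldimethylsilyloxy)benzene
Product: 4 3,5-bis(tert-butyldimethylsilyloxy)phenol, via arylboronic pinacol ester 3 (not isolated)
Conditions: [Ir(OMe)(cod)]2 (1.5 mol%), 4,4′-di-tert-butyl-2,2′-bipyridine (3 mol%), B2pin2 (1.0 equiv), THF, 80 °C; then 30% H2O2, aq. NaHCO3, 0 °C → rt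
Reagents that add atoms: hydrogen peroxide, OO (the new phenol oxygen); bis(pinacolato)diboron, CC1(C)OB(OC1(C)C)B1OC(C)(C)C(C)(C)O1 (the boronate group of 3 only)
Why: Sterically controlled C–H borylation by the [Ir(OMe)(cod)]2/bipyridine catalyst touches only C5 (the one C–H with no ortho substituent), and the hydroperoxide adduct of boronate 3 then undergoes the 1,2-shift of the aryl carbon from boron to oxygen (1,2-metallate rearrangement), which turns the resorcinol frame into a phloroglucinol with exactly one free OH.

Step 3
Reactants: 4 3,5-bis(tert-butyldimethylsilyloxy)phenol; 5 isoprene (2-methylbuta-1,3-diene)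
Product: 6 5,7-bis(tert-butyldimethylsilyloxy)-2,2-dimethylchromane
Conditions: 5 (1.5 equiv), AgOSO2CF3 (5 mol%), ClCH2CH2Cl, rt, 16 h
Reagents that add atoms: none
Why: AgOSO2CF3-mediated Friedel–Crafts prenylation ortho to the only free OH and Markovnikov hydroalkoxylation close the pyran ring (phenol–diene annulation); the two ortho carbons of 4 are equivalent and the para carbon is buried between two silyl ethers, so a single chroman results.

Step 4
Reactants: 6 5,7-bis(tert-butyldimethylsilyloxy)-2,2-dimethylchromane; 7 (R)-2-methylbutanoic acid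
Product: 10 (2R)-1-(5,7-dihydroxy-2,2-dimethylchroman-8-yl)-2-methylbutan-1-one, via mixed trifluoroacetic anhydride 8 (not isolated), via bis-silyl ketone 9 (not isolated)
Conditions: 7 (1.3 equiv), (CF3CO)2O (2 equiv), 85% H3PO4 (10 mol%), CH2Cl2, 0 °C → rt; evaporate; then 48% aq. HF, MeCN, 0 °C → rt
Reagents that add atoms: trifluoroacetic anhydride, O=C(OC(=O)C(F)(F)F)C(F)(F)F (the trifluoroacetyl group of 8 only; nothing stays in 10)
Why: Friedel–Crafts acylation by mixed anhydride 8 should go to C8 because C6 is walled in by two silyloxy groups while C8 has the tied-back ring oxygen on one side (the same bias that sends electrophiles to C8 of 5,7-di-O-protected flavans); the acidic, base-free medium leaves the R α-stereocentre of 7 untouched, and HF then removes both silyl groups.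

Step 5
Reactants: 6 5,7-bis(tert-butyldimethylsilyloxy)-2,2-dimethylchromane; 11 isobutyric acid (2-methylpropanoic acid)
Product: 14 1-(5,7-dihydroxy-2,2-dimethylchroman-8-yl)-2-methylpropan-1-one, via mixed trifluoroacetic anhydride 12 (not isolated), via bis-silyl ketone 13 (not isolated)
Conditions: 11 (1.3 equiv), (CF3CO)2O (2 equiv), 85% H3PO4 (10 mol%), CH2Cl2, 0 °C → rt; evaporate; then 48% aq. HF, MeCN, 0 °C → rt
Reagents that add atoms: trifluoroacetic anhydride, O=C(OC(=O)C(F)(F)F)C(F)(F)F (the trifluoroacetyl group of 12 only; nothing stays in 14)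
Why: Same sterically directed C8 Friedel–Crafts acylation and fluoride desilylation as in step 4, here with an achiral acid.

Step 6
Reactants: 15 5-methylhex-1-ene
Product: 16 6-methylheptanal
Conditions: CO/H2 (1:1, 10 bar), Rh(acac)(CO)2 (0.5 mol%), BiPhePhos ligand (1 mol%), toluene, 80 °C
Reagents that add atoms: carbon monoxide, [C-]#[O+]
Why: Rh(acac)(CO)2 with the bulky bisphosphite BiPhePhos hydroformylates an unbranched terminal alkene to the linear aldehyde with high selectivity (n-selective hydroformylation).

Step 7
Reactants: 14 1-(5,7-dihydroxy-2,2-dimethylchroman-8-yl)-2-methylpropan-1-one; 16 6-methylheptanal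
Product: 18 1-{5,7-dihydroxy-2,2-dimethyl-6-[6-methyl-1-(4-methylbenzenesulfonyl)heptyl]chroman-8-yl}-2-methylpropan-1-one (racemic at the sulfonyl-bearing carbon), via benzylic alcohol 17 (not isolated)
Conditions: p-TolSO2H (1.5 equiv), 16 (1.5 equiv), 4 Å molecular sieves, CH2Cl2, rt; 14 added slowly
Reagents that add atoms: 4-methylbenzenesulfinic acid, Cc1ccc(cc1)S(=O)O
Why: Acid-mediated hydroxyalkylation at C6 (the only free ring carbon of 14) gives benzylic alcohol 17, whose acid-promoted ionisation to the phenol-stabilised benzylic cation and capture at sulfur by the soft sulfinate give a storable sulfone (three-component sulfonylalkylation of a phenol); its new stereocentre is racemic and is erased in step 8.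

Step 8
Reactants: 18 1-{5,7-dihydroxy-2,2-dimethyl-6-[6-methyl-1-(4-methylbenzenesulfonyl)heptyl]chroman-8-yl}-2-methylpropan-1-one; 10 (2R)-1-(5,7-dihydroxy-2,2-dimethylchroman-8-yl)-2-methylbutan-1-one
Product: 20 (2R)-1-{6-[(1R)-1-[5,7-dihydroxy-2,2-dimethyl-8-(2-methylpropanoyl)chroman-6-yl]-6-methylheptyl]-5,7-dihydroxy-2,2-dimethylchroman-8-yl}-2-methylbutan-1-one, via ortho-quinone methide 19 (not isolated)
Conditions: N-[3,5-bis(trifluoromethyl)phenyl]squaramide of 9-amino-9-deoxy-epi-quinine or 9-amino-9-deoxy-epi-quinidine (10 mol%, whichever pseudoenantiomer leads to the R bridge carbon), NaHCO3 (3 equiv, finely ground), toluene/CHCl3 4:1, −20 °C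
Reagents that add atoms: none
Why: Proposed new method: enantioselective hetero-coupling of two acylphloroglucinols, in which the catalyst amine triggers E1cB loss of sulfinate from 18 to give planar quinone methide 19, the squaramide N–H bonds hold the carbonyl of 19 while the ammonium ion-pairs with the phenoxide of 10, and C6 of 10 (its only free ring carbon) adds to one face of the exocyclic CH= to set the bridge carbon as R before re-aromatisation; the closest known reaction type is the cinchona-squaramide/base-mediated asymmetric addition of naphthols and cyclic 1,3-dicarbonyl compounds to quinone methides released from 2-(1-sulfonylalkyl)phenols, not yet shown for an alkyl-substituted acylphloroglucinol quinone methide or an acylphloroglucinol nucleophile.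

**Compound list**

1 | resorcinol | Oc1cccc(O)c1 | starting material
2 | 1,3-bis(tert-butyldimethylsilyloxy)benzene | CC(C)(C)[Si](C)(C)Oc1cccc(O[Si](C)(C)C(C)(C)C)c1 | intermediate
3 | 2-[3,5-bis(tert-butyldimethylsilyloxy)phenyl]-4,4,5,5-tetramethyl-1,3,2-dioxaborolane | CC(C)(C)[Si](C)(C)Oc1cc(O[Si](C)(C)C(C)(C)C)cc(c1)B1OC(C)(C)C(C)(C)O1 | intermediate (not isolated)
4 | 3,5-bis(tert-butyldimethylsilyloxy)phenol | CC(C)(C)[Si](C)(C)Oc1cc(O)cc(O[Si](C)(C)C(C)(C)C)c1 | intermediate
5 | isoprene | C=CC(C)=C | starting material
6 | 5,7-bis(tert-butyldimethylsilyloxy)-2,2-dimethylchromane | CC1(C)CCc2c(O[Si](C)(C)C(C)(C)C)cc(O[Si](C)(C)C(C)(C)C)cc2O1 | intermediate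
7 | (R)-2-methylbutanoic acid | CC[C@@H](C)C(=O)O | starting material
8 | (2R)-2-methylbutanoic trifluoroacetic anhydride | CC[C@@H](C)C(=O)OC(=O)C(F)(F)F | intermediate (not isolated)
9 | (2R)-1-[5,7-bis(tert-butyldimethylsilyloxy)-2,2-dimethylchroman-8-yl]-2-methylbutan-1-one | CC[C@@H](C)C(=O)c1c(O[Si](C)(C)C(C)(C)C)cc(O[Si](C)(C)C(C)(C)C)c2c1OC(C)(C)CC2 | intermediate (not isolated)
10 | (2R)-1-(5,7-dihydroxy-2,2-dimethylchroman-8-yl)-2-methylbutan-1-one (ring A half) | CC[C@@H](C)C(=O)c1c(O)cc(O)c2c1OC(C)(C)CC2 | intermediate
11 | isobutyric acid | CC(C)C(=O)O | starting material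
12 | 2-methylpropanoic trifluoroacetic anhydride | CC(C)C(=O)OC(=O)C(F)(F)F | intermediate (not isolated)
13 | 1-[5,7-bis(tert-butyldimethylsilyloxy)-2,2-dimethylchroman-8-yl]-2-methylpropan-1-one | CC(C)C(=O)c1c(O[Si](C)(C)C(C)(C)C)cc(O[Si](C)(C)C(C)(C)C)c2c1OC(C)(C)CC2 | intermediate (not isolated)
14 | 1-(5,7-dihydroxy-2,2-dimethylchroman-8-yl)-2-methylpropan-1-one (ring B half) | CC(C)C(=O)c1c(O)cc(O)c2c1OC(C)(C)CC2 | intermediate
15 | 5-methylhex-1-ene | CC(C)CCC=C | starting material
16 | 6-methylheptanal | CC(C)CCCCC=O | intermediate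
17 | 1-[5,7-dihydroxy-6-(1-hydroxy-6-methylheptyl)-2,2-dimethylchroman-8-yl]-2-methylpropan-1-one (benzylic alcohol, racemic) | CC(C)C(=O)c1c(O)c(C(O)CCCCC(C)C)c(O)c2c1OC(C)(C)CC2 | intermediate (not isolated)
18 | 1-{5,7-dihydroxy-2,2-dimethyl-6-[6-methyl-1-(4-methylbenzenesulfonyl)heptyl]chroman-8-yl}-2-methylpropan-1-one (racemic) | CC(C)C(=O)c1c(O)c(C(CCCCC(C)C)S(=O)(=O)c2ccc(C)cc2)c(O)c2c1OC(C)(C)CC2 | intermediate
19 | 5-hydroxy-2,2-dimethyl-6-(6-methylheptylidene)-8-(2-methylpropanoyl)-3,4-dihydro-2H-chromen-7(6H)-one (ortho-quinone methide) | CC(C)C(=O)C1=C2OC(C)(C)CCC2=C(O)C(=CCCCCC(C)C)C1=O | intermediate (not isolated)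
20 | (2R)-1-{6-[(1R)-1-[5,7-dihydroxy-2,2-dimethyl-8-(2-methylpropanoyl)chroman-6-yl]-6-methylheptyl]-5,7-dihydroxy-2,2-dimethylchroman-8-yl}-2-methylbutan-1-one | CC[C@@H](C)C(=O)c1c(O)c([C@H](CCCCC(C)C)c2c(O)c3c(c(C(=O)C(C)C)c2O)OC(C)(C)CC3)c(O)c2c1OC(C)(C)CC2 | target

**Step count and risks**

Total steps: 8. Longest linear sequence: 6 (steps 1, 2, 3, 5, 7, 8).

Most likely to fail, first: step 8, the new coupling. Its selectivity is unproven, and the bridged product could revert under base. The fallback uses known chemistry and sets out from 18 (with 10). The coupling is run with achiral base only (NaHCO3, CH2Cl2, 0 °C), the established base-promoted release of a quinone methide from a 2-(1-sulfonylalkyl)phenol and C-alkylation of a phenol. This gives 20 together with its bridge epimer (2R)-1-{6-[(1S)-1-[5,7-dihydroxy-2,2-dimethyl-8-(2-methylpropanoyl)chroman-6-yl]-6-methylheptyl]-5,7-dihydroxy-2,2-dimethylchroman-8-yl}-2-methylbutan-1-one F1 in about equal amounts. Because the acyl centre is fixed as R, the two are diastereomers; they are separated by preparative HPLC on an amylose tris(3,5-dimethylphenylcarbamate) phase, and the route is rejoined at 20.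

Second: step 4 (step 5 shares the chemistry but risks less material). The C8 over C6 selectivity and the survival of the silyl ethers during acylation are argued by analogy, not proven. The fallback sets out from 4 and fixes the acyl position by an intramolecular transfer instead. Esterification of 4 with 7 (dicyclohexylcarbodiimide, catalytic 4-dimethylaminopyridine, CH2Cl2, 0 °C) gives 3,5-bis(tert-butyldimethylsilyloxy)phenyl (2R)-2-methylbutanoate F2. Photo-Fries rearrangement (254 nm, cyclohexane) moves the acyl group to the carbon ortho to the freed OH and gives (2R)-1-[2-hydroxy-4,6-bis(tert-butyldimethylsilyloxy)phenyl]-2-methylbutan-1-one F3. Isoprene with AgOSO2CF3 then alkylates the remaining ortho carbon and closes the pyran on that same OH, which comes back to the route at 9; 9 is desilylated as in step 4.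

Third: step 7. The benzylic cation formed from 17 can be intercepted by unreacted 14 (symmetrical dimer) or lose a proton to give the vinyl phenol before sulfinate traps it. The fallback sets out from 14 and builds the benzylic carbon by carbonyl addition. Vilsmeier–Haack formylation (POCl3, DMF, 0 °C → rt) at C6 gives 5,7-dihydroxy-2,2-dimethyl-8-(2-methylpropanoyl)chroman-6-carbaldehyde F4. 5-Methylhexylmagnesium bromide F5 is made from commercial 1-bromo-5-methylhexane and Mg in THF. Four equivalents at −40 °C (the first two deprotonate the phenols and are lost as 2-methylhexane) add to the formyl group and, after a dilute HCl quench, give the benzylic alcohol, which comes back to the route at 17, here isolated. p-TolSO2H in CH2Cl2 then converts 17 into 18 as in step 7.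

**Further compounds**

F1 | step 8 | (2R)-1-{6-[(1S)-1-[5,7-dihydroxy-2,2-dimethyl-8-(2-methylpropanoyl)chroman-6-yl]-6-methylheptyl]-5,7-dihydroxy-2,2-dimethylchroman-8-yl}-2-methylbutan-1-one | CC[C@@H](C)C(=O)c1c(O)c([C@@H](CCCCC(C)C)c2c(O)c3c(c(C(=O)C(C)C)c2O)OC(C)(C)CC3)c(O)c2c1OC(C)(C)CC2
F2 | step 4 | 3,5-bis(tert-butyldimethylsilyloxy)phenyl (2R)-2-methylbutanoate | CC[C@@H](C)C(=O)Oc1cc(O[Si](C)(C)C(C)(C)C)cc(O[Si](C)(C)C(C)(C)C)c1
F3 | step 4 | (2R)-1-[2-hydroxy-4,6-bis(tert-butyldimethylsilyloxy)phenyl]-2-methylbutan-1-one | CC[C@@H](C)C(=O)c1c(O)cc(O[Si](C)(C)C(C)(C)C)cc1O[Si](C)(C)C(C)(C)C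
F4 | step 7 | 5,7-dihydroxy-2,2-dimethyl-8-(2-methylpropanoyl)chroman-6-carbaldehyde | CC(C)C(=O)c1c(O)c(C=O)c(O)c2c1OC(C)(C)CC2
F5 | step 7 | 5-methylhexylmagnesium bromide | CC(C)CCCC[Mg]Br
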